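**Retrosynthetic overview** (germacrane numbering: C1=C10(Me), C4(Me)–C5 oxirane, C6 ester, C7 isopropyl, C8 OH)
1. 23 ⇐ 22 (phenol silyl ether); the ten-membered ring is opened at C1–C2 to alkenyl iodide/alkyl bromide 21, closed by a Ni-catalysed reductive coupling.
2. 21 ⇐ epoxy aldol 20 + aldehyde 16: one Evans–Tishchenko step sets C8 (1,3-anti) and puts the aroyl group on O6.
3. 20 ⇐ 19 (hydroxyl-directed epoxidation, C4/C5) ⇐ dienone 12 + bromo-enal 5 (asymmetric reductive syn-aldol, C6–C7 bond).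
4. 5 ⇐ but-3-yn-1-ol; 12 ⇐ 3-methylbut-2-enal + propargyl bromide; 16 ⇐ 4-bromophenol.
5. Ring order: oxirane first on the open chain (step 10), ten-membered carbocycle second (step 12).

Assumption: (R)-BINAPO is taken to direct si-face addition to the aldehyde in step 9, giving the (5S,6R) aldol; if the sense is the reverse, (S)-BINAPO is used.

**Step 1**
Reactants: 1 but-3-yn-1-ol
Product: 3 (2E)-3-methylpent-2-ene-1,5-diol, via alkenylalane 2 (not isolated)
Conditions: AlMe3 (3 equiv), Cp2ZrCl2 (0.25 equiv), CH2Cl2, 0 °C → rt; volatiles off; n-BuLi, THF, −78 °C; (CH2O)n, rt; aq. Rochelle salt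
Reagents that add atoms: trimethylaluminium C[Al](C)C; formaldehyde (as paraformaldehyde) C=O
Why: Negishi Zr-catalysed carboalumination adds Me and Al syn across the alkyne with Me on the internal carbon, and the alanate is hydroxymethylated with retention, fixing the E C4=C5 olefin.

**Step 2**
Reactants: 3 (2E)-3-methylpent-2-ene-1,5-diol
Product: 4 (2E)-5-hydroxy-3-methylpent-2-enal
Conditions: MnO2 (15 equiv), CH2Cl2, rt
Reagents that add atoms: none
Why: MnO2 oxidises only the allylic primary alcohol and leaves the homoallylic one (chemoselective allylic oxidation).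

**Step 3**
Reactants: 4 (2E)-5-hydroxy-3-methylpent-2-enal
Product: 5 (2E)-5-bromo-3-methylpent-2-enal
Conditions: PPh3, NBS, CH2Cl2, −20 → 0 °C
Reagents that add atoms: N-bromosuccinimide O=C1CCC(=O)N1Br
Why: Appel-type bromination through the alkoxyphosphonium salt converts the primary alcohol under neutral conditions that leave the enal untouched.

**Step 4**
Reactants: 6 3-methylbut-2-enal; 7 3-bromoprop-1-yne
Product: 9 rac-2-methylhept-2-en-6-yn-4-ol, via allenylzinc bromide 8 (not isolated)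
Conditions: Zn dust, THF, 0 °C → rt; aq. NH4Cl
Reagents that add atoms: none
Why: Zinc Barbier propargylation, in which allenylzinc bromide adds 1,2 to the enal by an SE2′ path to give the homopropargylic alcohol (the carbinol centre is removed in step 6).

**Step 5**
Reactants: 9 rac-2-methylhept-2-en-6-yn-4-ol
Product: 11 rac-(6E)-7-iodo-2,6-dimethylhepta-2,6-dien-4-ol, via alkenylalane 10 (not isolated)
Conditions: AlMe3 (3 equiv), Cp2ZrCl2 (0.3 equiv), CH2Cl2, 0 °C → rt; I2, THF, −30 °C; aq. Na2S2O3, Rochelle salt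
Reagents that add atoms: trimethylaluminium C[Al](C)C; iodine I-I
Why: Negishi carboalumination of the homopropargylic alkoxide followed by iodinolysis with retention gives the E alkenyl iodide, which fixes the C1=C10 geometry.

**Step 6**
Reactants: 11 rac-(6E)-7-iodo-2,6-dimethylhepta-2,6-dien-4-ol
Product: 12 (6E)-7-iodo-2,6-dimethylhepta-2,6-dien-4-one
Conditions: MnO2 (15 equiv), CH2Cl2, rt
Reagents that add atoms: none
Why: Neutral MnO2 allylic oxidation gives the β,β-dimethyl enone without moving the skipped iodoalkene into conjugation.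

**Step 7**
Reactants: 13 4-bromophenol
Product: 14 (4-bromophenoxy)(tert-butyl)dimethylsilane
Conditions: TBSCl, imidazole, CH2Cl2, rt
Reagents that add atoms: tert-butyl(chloro)dimethylsilane CC(C)(C)[Si](C)(C)Cl
Why: Standard imidazole-promoted silylation of a phenol.

**Step 8**
Reactants: 14 (4-bromophenoxy)(tert-butyl)dimethylsilane
Product: 16 4-[(tert-butyldimethylsilyl)oxy]benzaldehyde, via aryllithium 15 (not isolated)
Conditions: n-BuLi, THF, −78 °C; DMF, −78 → 0 °C; AcOH
Reagents that add atoms: N,N-dimethylformamide CN(C)C=O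
Why: Bromine–lithium exchange followed by Bouveault formylation with DMF.

**Step 9**
Reactants: 12 (6E)-7-iodo-2,6-dimethylhepta-2,6-dien-4-one; 5 (2E)-5-bromo-3-methylpent-2-enal
Product: 19 (1E,5S,6R,7E)-10-bromo-6-hydroxy-1-iodo-2,8-dimethyl-5-(propan-2-yl)deca-1,7-dien-4-one, via trichlorosilyl enolate 17 (not isolated), via trichlorosilyl aldolate 18 (not isolated)
Conditions: HSiCl3 (1.2 equiv), (R)-BINAPO (10 mol %), EtCN, −40 °C; then 5, −78 °C; aq. NaHCO3
Reagents that add atoms: none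
Why: Lewis-base-catalysed trichlorosilane reductive aldol, in which 1,4-hydride delivery to the s-cis enone gives only the Z trichlorosilyl enolate on the isopropyl side, and this adds through a closed BINAPO-bound transition state to the si face of 5 to give the syn aldol with C7 (5S) and C6 (6R).

**Step 10**
Reactants: 19 (1E,5S,6R,7E)-10-bromo-6-hydroxy-1-iodo-2,8-dimethyl-5-(propan-2-yl)deca-1,7-dien-4-one
Product: 20 (1S,2S,5E)-1-[(2R,3R)-3-(2-bromoethyl)-3-methyloxiran-2-yl]-1-hydroxy-6-iodo-5-methyl-2-(propan-2-yl)hex-5-en-3-one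
Conditions: mCPBA, NaHCO3, CH2Cl2, 0 °C
Reagents that add atoms: 3-chloroperoxybenzoic acid OOC(=O)c1cccc(Cl)c1
Why: Hydroxyl-directed peracid epoxidation under allylic 1,3-strain control, where the cis methyl holds the carbinol C–H in the olefin plane and the peracid, hydrogen-bonded to OH, attacks anti to C7 to give the threo (4R,5R) epoxy alcohol, the iodoalkene being too electron-poor to react.

**Step 11**
Reactants: 20 (1S,2S,5E)-1-[(2R,3R)-3-(2-bromoethyl)-3-methyloxiran-2-yl]-1-hydroxy-6-iodo-5-methyl-2-(propan-2-yl)hex-5-en-3-one; 16 4-[(tert-butyldimethylsilyl)oxy]benzaldehyde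
Product: 21 (1S,2R,3R,5E)-1-[(2R,3R)-3-(2-bromoethyl)-3-methyloxiran-2-yl]-3-hydroxy-6-iodo-5-methyl-2-(propan-2-yl)hex-5-en-1-yl 4-[(tert-butyldimethylsilyl)oxy]benzoate
Conditions: SmI2 (0.3 equiv), 16 (5 equiv), THF, −10 °C
Reagents that add atoms: none
Why: Evans–Tishchenko reduction, in which the samarium-bound hemiacetal of 20 and 16 delivers hydride to the ketone through a chair-like bicyclic transition state, giving the 1,3-anti C8 alcohol (R) and leaving the aroyl group on O6.

**Step 12**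
Reactants: 21 (1S,2R,3R,5E)-1-[(2R,3R)-3-(2-bromoethyl)-3-methyloxiran-2-yl]-3-hydroxy-6-iodo-5-methyl-2-(propan-2-yl)hex-5-en-1-yl 4-[(tert-butyldimethylsilyl)oxy]benzoate
Product: 22 (1R,2S,3R,4R,6E,10R)-4-hydroxy-6,10-dimethyl-3-(propan-2-yl)-11-oxabicyclo[8.1.0]undec-6-en-2-yl 4-[(tert-butyldimethylsilyl)oxy]benzoate
Conditions: NiBr2(dme) (30 mol %), 4,4′-di-tert-butyl-2,2′-bipyridine (33 mol %), Mn powder (4 equiv), DMA, 25 °C; 21 added by syringe pump over 12 h (final 2 mM)
Reagents that add atoms: none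
Why: Proposed new method: an intramolecular nickel-catalysed reductive alkenyl–alkyl cross-electrophile coupling at high dilution, in which bipyridine-ligated zerovalent nickel inserts into the alkenyl C–I bond with retention of the E geometry, a monovalent nickel species abstracts bromine from the tethered primary bromide, the C2 radical is captured by the alkenylnickel centre of the same molecule, and the trivalent nickel intermediate reductively eliminates the C1–C2 bond while Mn returns the catalyst to the zerovalent state; the trans-oxirane and E-olefin hold both chain ends on one side as in the crown conformer of germacrane 4,5-epoxides, and the closest known reactions are the intermolecular Weix-type alkenyl halide/alkyl halide cross-electrophile coupling and nickel-catalysed reductive aryl–alkyl macrocyclisations, neither yet shown for a ten-membered carbocycle.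

**Step 13**
Reactants: 22 (1R,2S,3R,4R,6E,10R)-4-hydroxy-6,10-dimethyl-3-(propan-2-yl)-11-oxabicyclo[8.1.0]undec-6-en-2-yl 4-[(tert-butyldimethylsilyl)oxy]benzoate
Product: 23 (1R,2S,3R,4R,6E,10R)-4-hydroxy-6,10-dimethyl-3-(propan-2-yl)-11-oxabicyclo[8.1.0]undec-6-en-2-yl 4-hydroxybenzoate
Conditions: Bu4NF, AcOH (1:1), THF, 0 °C
Reagents that add atoms: none
Why: Fluoride cleaves the aryl silyl ether, and the acetic acid buffer suppresses O6→O8 acyl migration and transannular opening of the oxirane.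

**Compound list**
1 | but-3-yn-1-ol | OCCC#C | starting material
2 | [(1E)-4-[(dimethylalumanyl)oxy]-2-methylbut-1-en-1-yl]dimethylalumane | C[Al](C)/C=C(\C)CCO[Al](C)C | intermediate
3 | (2E)-3-methylpent-2-ene-1,5-diol | OC/C=C(\C)CCO | intermediate
4 | (2E)-5-hydroxy-3-methylpent-2-enal | O=C/C=C(\C)CCO | intermediate
5 | (2E)-5-bromo-3-methylpent-2-enal | O=C/C=C(\C)CCBr | intermediate
6 | 3-methylbut-2-enal | CC(C)=CC=O | starting material
7 | 3-bromoprop-1-yne | BrCC#C | starting material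
8 | propa-1,2-dienylzinc bromide | C=C=C[Zn]Br | intermediate
9 | rac-2-methylhept-2-en-6-yn-4-ol | CC(C)=CC(O)CC#C | intermediate
10 | [(1E)-4-[(dimethylalumanyl)oxy]-2,6-dimethylhepta-1,5-dien-1-yl]dimethylalumane (racemic) | C[Al](C)/C=C(\C)CC(O[Al](C)C)C=C(C)C | intermediate
11 | rac-(6E)-7-iodo-2,6-dimethylhepta-2,6-dien-4-ol | CC(C)=CC(O)C/C(C)=C/I | intermediate
12 | (6E)-7-iodo-2,6-dimethylhepta-2,6-dien-4-one | CC(C)=CC(=O)C/C(C)=C/I | intermediate
13 | 4-bromophenol | Oc1ccc(Br)cc1 | starting material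
14 | (4-bromophenoxy)(tert-butyl)dimethylsilane | CC(C)(C)[Si](C)(C)Oc1ccc(Br)cc1 | intermediate
15 | {4-[(tert-butyldimethylsilyl)oxy]phenyl}lithium | [Li]c1ccc(O[Si](C)(C)C(C)(C)C)cc1 | intermediate
16 | 4-[(tert-butyldimethylsilyl)oxy]benzaldehyde | CC(C)(C)[Si](C)(C)Oc1ccc(C=O)cc1 | intermediate
17 | trichloro{[(3Z,6E)-7-iodo-2,6-dimethylhepta-3,6-dien-4-yl]oxy}silane | CC(C)/C=C(\O[Si](Cl)(Cl)Cl)C/C(C)=C/I | intermediate
18 | O-trichlorosilyl ether of 19 (same configuration) | BrCC/C(C)=C/[C@@H](O[Si](Cl)(Cl)Cl)[C@H](C(C)C)C(=O)C/C(C)=C/I | intermediate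
19 | (1E,5S,6R,7E)-10-bromo-6-hydroxy-1-iodo-2,8-dimethyl-5-(propan-2-yl)deca-1,7-dien-4-one | BrCC/C(C)=C/[C@@H](O)[C@H](C(C)C)C(=O)C/C(C)=C/I | intermediate
20 | (1S,2S,5E)-1-[(2R,3R)-3-(2-bromoethyl)-3-methyloxiran-2-yl]-1-hydroxy-6-iodo-5-methyl-2-(propan-2-yl)hex-5-en-3-one | BrCC[C@@]1(C)O[C@@H]1[C@@H](O)[C@H](C(C)C)C(=O)C/C(C)=C/I | intermediate
21 | (1S,2R,3R,5E)-1-[(2R,3R)-3-(2-bromoethyl)-3-methyloxiran-2-yl]-3-hydroxy-6-iodo-5-methyl-2-(propan-2-yl)hex-5-en-1-yl 4-[(tert-butyldimethylsilyl)oxy]benzoate | BrCC[C@@]1(C)O[C@@H]1[C@@H](OC(=O)c2ccc(O[Si](C)(C)C(C)(C)C)cc2)[C@H](C(C)C)[C@H](O)C/C(C)=C/I | intermediate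
22 | (1R,2S,3R,4R,6E,10R)-4-hydroxy-6,10-dimethyl-3-(propan-2-yl)-11-oxabicyclo[8.1.0]undec-6-en-2-yl 4-[(tert-butyldimethylsilyl)oxy]benzoate | C/C1=C\CC[C@@]2(C)O[C@@H]2[C@@H](OC(=O)c2ccc(O[Si](C)(C)C(C)(C)C)cc2)[C@H](C(C)C)[C@H](O)C1 | intermediate
23 | (1R,2S,3R,4R,6E,10R)-4-hydroxy-6,10-dimethyl-3-(propan-2-yl)-11-oxabicyclo[8.1.0]undec-6-en-2-yl 4-hydroxybenzoate (CNP0319712.1) | C/C1=C\CC[C@@]2(C)O[C@@H]2[C@@H](OC(=O)c2ccc(O)cc2)[C@H](C(C)C)[C@H](O)C1 | target

**Step count and risks**
Total step count: 13. Longest linear sequence: 8 steps (1, 2, 3, 9, 10, 11, 12, 13; the sequence 4, 5, 6, 9–13 is equally long).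

Steps most likely to fail:

Step 12 (the proposed new macrocyclisation). The risks are dimerisation, reduction of either halide, and opening of the oxirane by metal halides. The fallback sets out from 21 and rejoins at 23, replacing the radical cross-electrophile manifold by a two-electron coupling of a preformed organometallic. The C8 hydroxyl is capped (Et3SiOTf, 2,6-lutidine, CH2Cl2, −78 °C) to give the triethylsilyl ether of 21 F1. Finkelstein exchange (NaI, acetone, 45 °C) gives the primary iodide F2. Activated Zn dust (THF/DMA, 35 °C) inserts only into the alkyl C–I bond to give the alkylzinc iodide F3. Slow addition of F3 to Pd2(dba)3/SPhos (THF, 45 °C) effects an intramolecular Negishi sp3–sp2 coupling to the bis-silylated macrocycle F4. Bu4NF/AcOH removes both silyl groups and gives 23.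

Step 9. The dialkyl β,β-dimethyl enone and the aliphatic enal lie outside the usual aryl substrate range of the trichlorosilane reductive aldol, so yield and ee are uncertain. The fallback sets out from 12 and 5 and rejoins at 19, using an isolated enol silane and chiral Lewis-acid catalysis. Conjugate hydrosilylation of 12 with catalytic [(Ph3P)CuH]6 and PhMe2SiH (toluene, rt) gives the (Z)-dimethyl(phenyl)silyl enol ether F5. A syn-selective Mukaiyama aldol of F5 with 5 under Yamamoto's chiral acyloxyborane catalyst (from BH3·THF and (2S,3S)-2-O-(2,6-diisopropoxybenzoyl)tartaric acid, 20 mol %, EtCN, −78 °C) gives the O-silyl aldol F6. 1 M HCl/THF releases 19.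

Step 11. The new C8 samarium alkoxide may open the 4,5-oxirane to a tetrahydrofuran, and the acyl group may migrate. The fallback sets out from 20 and 16 and rejoins at 21, separating acylation from a reagent-controlled reduction. Pinnick oxidation of 16 (NaClO2, NaH2PO4, 2-methylbut-2-ene, t-BuOH/H2O) gives 4-[(tert-butyldimethylsilyl)oxy]benzoic acid F7. Steglich esterification of 20 with F7 (DCC, DMAP, CH2Cl2, 0 °C) gives the β-aroyloxy ketone F8. Corey–Bakshi–Shibata reduction ((S)-2-methyl-CBS-oxazaborolidine, catecholborane, toluene, −78 °C) sets the C8 carbinol (R) and gives 21.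

**Further compounds**
F1 | step 12 | C8-O-triethylsilyl ether of 21 | BrCC[C@@]1(C)O[C@@H]1[C@@H](OC(=O)c2ccc(O[Si](C)(C)C(C)(C)C)cc2)[C@H](C(C)C)[C@H](O[Si](CC)(CC)CC)C/C(C)=C/I
F2 | step 12 | primary iodide corresponding to F1 (CH2CH2I in place of CH2CH2Br) | ICC[C@@]1(C)O[C@@H]1[C@@H](OC(=O)c2ccc(O[Si](C)(C)C(C)(C)C)cc2)[C@H](C(C)C)[C@H](O[Si](CC)(CC)CC)C/C(C)=C/I
F3 | step 12 | alkylzinc iodide from F2 | I[Zn]CC[C@@]1(C)O[C@@H]1[C@@H](OC(=O)c2ccc(O[Si](C)(C)C(C)(C)C)cc2)[C@H](C(C)C)[C@H](O[Si](CC)(CC)CC)C/C(C)=C/I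
F4 | step 12 | C8-O-triethylsilyl ether of 22 | C/C1=C\CC[C@@]2(C)O[C@@H]2[C@@H](OC(=O)c2ccc(O[Si](C)(C)C(C)(C)C)cc2)[C@H](C(C)C)[C@H](O[Si](CC)(CC)CC)C1
F5 | step 9 | {[(3Z,6E)-7-iodo-2,6-dimethylhepta-3,6-dien-4-yl]oxy}dimethyl(phenyl)silane | CC(C)/C=C(\O[Si](C)(C)c1ccccc1)C/C(C)=C/I
F6 | step 9 | O-dimethyl(phenyl)silyl ether of 19 | BrCC/C(C)=C/[C@@H](O[Si](C)(C)c1ccccc1)[C@H](C(C)C)C(=O)C/C(C)=C/I
F7 | step 11 | 4-[(tert-butyldimethylsilyl)oxy]benzoic acid | CC(C)(C)[Si](C)(C)Oc1ccc(cc1)C(O)=O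
F8 | step 11 | O6-aroyl ester of 20 (C8 ketone retained) | BrCC[C@@]1(C)O[C@@H]1[C@@H](OC(=O)c2ccc(O[Si](C)(C)C(C)(C)C)cc2)[C@H](C(C)C)C(=O)C/C(C)=C/I
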